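**Retrosynthetic overview**
- Target ⇐ silyl ether of the primary allylic alcohol (final desilylation).
- The γ-lactone, the only ring, is closed second to last by carbonyl allylboration/lactonisation (C6–C7 bond) between a 2-(methoxycarbonyl)allylboronate that already carries the C8 methacrylate and (E)-4-acetoxy-3-methylbut-2-enal.
- Key step: the allylboronate arises by a 1,2-metallate shift (alkenyl carbon migrates from boron to an iodomethyl carbon) after copper hydride syn-hydrocupration of a γ-(methacryloyloxy) ynoate. This forms the exo-methylene C–C bond and fixes the alkene geometry that becomes the trans ring relationship.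
- Ynoate ⇐ methyl propiolate + a β,γ-unsaturated aldehyde (from (E)-3-methylpent-2-en-4-yn-1-ol) by Zn/ProPhenol alkynylation, which sets C8.
- Enal ⇐ propargyl alcohol by Zr-catalysed carboalumination/iodination, Pd formylation and acetylation.

Position labels: C6 = lactone O–CH, C7 = ring CH bearing the side chain, C8 = CH–O(methacrylate).
Assumption: (S,S)-ProPhenol is taken to give the 4R propargylic alcohol; the antipodal ligand is used if the first Mosher analysis shows the opposite sense.

**Step 1**
Reactants: 1 (E)-3-methylpent-2-en-4-yn-1-ol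
Product: 2 (E)-tert-butyldimethyl[(3-methylpent-2-en-4-yn-1-yl)oxy]silane
Conditions: TBSCl (1.1 equiv), imidazole (2 equiv), CH2Cl2, 0 °C → rt
Reagents that add atoms: tert-butyldimethylsilyl chloride CC(C)(C)[Si](C)(C)Cl
Why: Imidazole-promoted O-silylation (substitution at silicon) masks the primary allylic alcohol that must be the only free hydroxyl at the end.

**Step 2**
Reactants: 2
Product: 3 (E)-5-[(tert-butyldimethylsilyl)oxy]-3-methylpent-3-enal
Conditions: [CpRu(MeCN)3]PF6 (3 mol%), 5,5′-bis(trifluoromethyl)-2,2′-bipyridine (3 mol%), NMP/H2O 4:1, 25 °C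
Reagents that add atoms: water O
Why: Ruthenium-catalysed anti-Markovnikov alkyne hydration (water adds to the α-carbon of a Ru vinylidene) gives the aldehyde at neutral pH and room temperature, so the trisubstituted E alkene stays out of conjugation.

**Step 3**
Reactants: 3; 4 methyl propiolate
Product: 6 methyl (4R,6E)-8-[(tert-butyldimethylsilyl)oxy]-4-hydroxy-6-methyloct-6-en-2-ynoate, via methylzinc alkynylide 5 (not isolated)
Conditions: 4 (3 equiv), Me2Zn (3 equiv), (S,S)-ProPhenol (20 mol%), Ph3PO (40 mol%), toluene, 0–4 °C, 36 h; aq. NH4Cl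
Reagents that add atoms: none
Why: Catalytic asymmetric alkynylation of an aldehyde: the dinuclear zinc–ProPhenol complex binds 3 and the alkynylzinc 5 and delivers the alkynyl group to the Si face, setting C8 as 4R.

**Step 4**
Reactants: 6
Product: 7 methyl (4R,6E)-8-[(tert-butyldimethylsilyl)oxy]-6-methyl-4-(methacryloyloxy)oct-6-en-2-ynoate
Conditions: methacryloyl chloride (1.3 equiv), pyridine (3 equiv), DMAP (5 mol%), CH2Cl2, −10 → 0 °C
Reagents that add atoms: methacryloyl chloride C=C(C)C(Cl)=O
Why: DMAP-catalysed O-acylation installs the methacrylate early without touching the C8–O bond (configuration retained), and the weak base avoids ynoate-to-allene isomerisation.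

**Step 5**
Reactants: 7
Product: 10 methyl (2Z,4R,6E)-8-[(tert-butyldimethylsilyl)oxy]-6-methyl-4-(methacryloyloxy)-2-[(4,4,5,5-tetramethyl-1,3,2-dioxaborolan-2-yl)methyl]octa-2,6-dienoate, via α-cuprio enoate 8 (not isolated), via boron ate complex 9 (not isolated)
Conditions: [(Ph3P)CuH]6 (0.18 equiv, 1.08 equiv hydride), THF/toluene, −40 °C, 1 h; then ICH2Bpin (1.5 equiv), DMPU (3 equiv), −40 → 0 °C; pH 7 buffer
Reagents that add atoms: 2-(iodomethyl)-4,4,5,5-tetramethyl-1,3,2-dioxaborolane ICB1OC(C)(C)C(C)(C)O1
Why: Proposed new method: the phosphine-ligated copper hydride adds syn to the ynoate (hydride to C3, copper to C2; the unhindered ynoate should react before the α-substituted methacrylate, and no proton source is present) to give 8, whose alkenyl carbon is transferred to the Lewis-acidic boron of ICH2Bpin to form the tetracoordinate boronate 9, in which that carbon migrates from boron to the neighbouring CH2 with loss of iodide (1,2-metallate shift, copper as halophile), forming the C2–CH2 bond with retention of geometry (C4 cis to CO2Me, also the isomer expected if the copper allenolate equilibrates); the closest known reaction type is Matteson-type trapping of α-metalated acrylates (from carbocupration or i-Bu2AlH/HMPA reduction of ynoates) with halomethylboronates, which has not been shown with a copper hydride as hydride source or in the presence of a second acrylate.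

**Step 6**
Reactants: 11 prop-2-yn-1-ol
Product: 13 (E)-3-iodo-2-methylprop-2-en-1-ol, via alkenylalane 12 (not isolated)
Conditions: Me3Al (3 equiv), Cp2ZrCl2 (0.25 equiv), CH2Cl2, 0 °C → rt, 16 h; then I2 (1.2 equiv), THF, −30 → 0 °C; aq. potassium sodium tartrate
Reagents that add atoms: trimethylaluminium C[Al](C)C; iodine II
Why: Negishi zirconium-catalysed carboalumination adds methyl and aluminium syn (methyl to the internal carbon), and iodinolysis of the carbon–aluminium bond with retention gives the E iodide only.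

**Step 7**
Reactants: 13
Product: 14 (E)-4-hydroxy-3-methylbut-2-enal
Conditions: CO (3 atm), Pd(PPh3)4 (4 mol%), Bu3SnH (1.1 equiv, syringe pump over 3 h), THF, 50 °C
Reagents that add atoms: carbon monoxide [C-]#[O+]
Why: Palladium-catalysed reductive carbonylation (formylation): oxidative addition of the alkenyl iodide to zerovalent palladium with retention, CO insertion and hydride transfer from tin give the E enal; running it on the free alcohol avoids π-allyl chemistry of an allylic acetate.

**Step 8**
Reactants: 14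
Product: 15 (E)-4-acetoxy-3-methylbut-2-enal [(2E)-2-methyl-4-oxobut-2-en-1-yl acetate]
Conditions: Ac2O (1.5 equiv), pyridine (2 equiv), DMAP (2 mol%), CH2Cl2, 0 °C
Reagents that add atoms: acetic anhydride CC(=O)OC(C)=O
Why: Standard DMAP-catalysed acetylation of the primary allylic alcohol; the E geometry cannot lactolise or isomerise under these conditions.

**Step 9**
Reactants: 10; 15
Product: 17 (1R,3E)-1-[(2R,3R)-2-[(1E)-3-acetoxy-2-methylprop-1-en-1-yl]-4-methylidene-5-oxooxolan-3-yl]-5-[(tert-butyldimethylsilyl)oxy]-3-methylpent-3-en-1-yl 2-methylprop-2-enoate, via borate ester 16 (not isolated)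
Conditions: 15 (1.5 equiv), Sc(OTf)3 (10 mol%), 4 Å MS, toluene, −20 °C → rt, 12 h; then p-TsOH·H2O (10 mol%), rt, 2 h
Reagents that add atoms: none
Why: Lewis-acid-catalysed carbonyl allylboration through a closed chair transition state followed by lactonisation: the C8 substituent is trans to CH2B and the aldehyde alkenyl group is equatorial, which gives the anti adduct (6,7-trans ring, C6 R); A(1,3) strain with the cis CO2Me holds the C8–H in the alkene plane so the aldehyde adds anti to the C9 chain with the acyloxy group outside (C7 R); the C6 borate then closes onto the methyl ester, and the other lactone cannot form because O8 is already acylated.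

**Step 10**
Reactants: 17
Product: 18 (1R,3E)-1-[(2R,3R)-2-[(1E)-3-acetoxy-2-methylprop-1-en-1-yl]-4-methylidene-5-oxooxolan-3-yl]-5-hydroxy-3-methylpent-3-en-1-yl 2-methylprop-2-enoate (CNP0323189.1)
Conditions: HF·pyridine (excess), pyridine/THF, 0 °C → rt
Reagents that add atoms: none
Why: Fluoride-mediated desilylation under buffered acidic conditions frees the primary allylic alcohol without acyl migration or conjugate addition to the α-methylene lactone or methacrylate.

**Compound list**
1 | (E)-3-methylpent-2-en-4-yn-1-ol | C#C/C(C)=C/CO | starting material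
2 | (E)-tert-butyldimethyl[(3-methylpent-2-en-4-yn-1-yl)oxy]silane | C#C/C(C)=C/CO[Si](C)(C)C(C)(C)C | intermediate
3 | (E)-5-[(tert-butyldimethylsilyl)oxy]-3-methylpent-3-enal | O=CC/C(C)=C/CO[Si](C)(C)C(C)(C)C | intermediate
4 | methyl propiolate | C#CC(=O)OC | starting material
5 | methyl 3-(methylzincio)prop-2-ynoate (methylzinc alkynylide) | C[Zn]C#CC(=O)OC | intermediate (not isolated)
6 | methyl (4R,6E)-8-[(tert-butyldimethylsilyl)oxy]-4-hydroxy-6-methyloct-6-en-2-ynoate | O[C@H](C/C(C)=C/CO[Si](C)(C)C(C)(C)C)C#CC(=O)OC | intermediate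
7 | methyl (4R,6E)-8-[(tert-butyldimethylsilyl)oxy]-6-methyl-4-(methacryloyloxy)oct-6-en-2-ynoate | C=C(C)C(=O)O[C@H](C/C(C)=C/CO[Si](C)(C)C(C)(C)C)C#CC(=O)OC | intermediate
8 | methyl (2E,4R,6E)-2-cuprio-8-[(tert-butyldimethylsilyl)oxy]-6-methyl-4-(methacryloyloxy)octa-2,6-dienoate (α-cuprio enoate, Ph3P ligands omitted) | C=C(C)C(=O)O[C@H](C/C(C)=C/CO[Si](C)(C)C(C)(C)C)/C=C(/[Cu])\C(=O)OC | intermediate (not isolated)
9 | copper salt of the alkenyl(iodomethyl)(pinacolato)borate formed from 8 and ICH2Bpin (boron ate complex) | C=C(C)C(=O)O[C@H](C/C(C)=C/CO[Si](C)(C)C(C)(C)C)/C=C(/[B-]1(CI)OC(C)(C)C(C)(C)O1)\C(=O)OC.[Cu+] | intermediate (not isolated)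
10 | methyl (2Z,4R,6E)-8-[(tert-butyldimethylsilyl)oxy]-6-methyl-4-(methacryloyloxy)-2-[(4,4,5,5-tetramethyl-1,3,2-dioxaborolan-2-yl)methyl]octa-2,6-dienoate | C=C(C)C(=O)O[C@H](C/C(C)=C/CO[Si](C)(C)C(C)(C)C)/C=C(/CB1OC(C)(C)C(C)(C)O1)\C(=O)OC | intermediate
11 | prop-2-yn-1-ol | C#CCO | starting material
12 | dimethyl[(E)-3-(dimethylalumanyloxy)-2-methylprop-1-en-1-yl]alane (alkenylalane) | C[Al](C)OC/C(C)=C/[Al](C)C | intermediate (not isolated)
13 | (E)-3-iodo-2-methylprop-2-en-1-ol | OC/C(C)=C/I | intermediate
14 | (E)-4-hydroxy-3-methylbut-2-enal | OC/C(C)=C/C=O | intermediate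
15 | (E)-4-acetoxy-3-methylbut-2-enal | CC(=O)OC/C(C)=C/C=O | intermediate
16 | open-chain pinacol borate of the allylboration adduct: methyl ester with C6–O–Bpin, C7 bearing C(=CH2)CO2Me, C8 methacrylate, same configurations as 17 | C=C(C)C(=O)O[C@H](C/C(C)=C/CO[Si](C)(C)C(C)(C)C)[C@@H](C(=C)C(=O)OC)[C@H](OB1OC(C)(C)C(C)(C)O1)/C=C(\C)COC(C)=O | intermediate (not isolated)
17 | (1R,3E)-1-[(2R,3R)-2-[(1E)-3-acetoxy-2-methylprop-1-en-1-yl]-4-methylidene-5-oxooxolan-3-yl]-5-[(tert-butyldimethylsilyl)oxy]-3-methylpent-3-en-1-yl 2-methylprop-2-enoate | C=C(C)C(=O)O[C@H](C/C(C)=C/CO[Si](C)(C)C(C)(C)C)[C@H]1C(=C)C(=O)O[C@@H]1/C=C(\C)COC(C)=O | intermediate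
18 | (1R,3E)-1-[(2R,3R)-2-[(1E)-3-acetoxy-2-methylprop-1-en-1-yl]-4-methylidene-5-oxooxolan-3-yl]-5-hydroxy-3-methylpent-3-en-1-yl 2-methylprop-2-enoate | C=C(C)C(=O)O[C@H](C/C(C)=C/CO)[C@H]1C(=C)C(=O)O[C@@H]1/C=C(\C)COC(C)=O | target

**Totals**
Total steps: 10. Longest linear sequence: 7 (steps 1, 2, 3, 4, 5, 9, 10).

**Steps most likely to fail**

1. Step 5 (proposed new step). The copper hydride may also reduce the methacrylate, the allenolate may be borylmethylated on oxygen, or the acyl group may transfer within the enolate. Fallback with known chemistry, setting out from 6 and returning at 17: silylate 6 (TESCl, imidazole) to the C8 triethylsilyl ether F1. Reduce the ynoate conjugatively with i-Bu2AlH/HMPA (THF, 0 °C) and trap the α-aluminio enoate with ICH2Bpin (the established halomethylboronate trapping, same 1,2-metallate shift) to give the silyloxy allylboronate F2. Sc(OTf)3-catalysed allylboration/lactonisation with 15 gives the C8-silyloxy lactone F3. PPTS in MeOH at 0 °C removes the secondary TES group selectively to give the C8 alcohol F4; translactonisation is disfavoured because the alternative lactone would be cis. Methacryloyl chloride/pyridine/DMAP then gives 17.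

2. Step 9. The facial selectivity rests on an acyclic A(1,3) model that is untested for this reagent, the electron-poor allylboronate may be sluggish, and acid could ionise the allylic C6–O bond. Fallback using ring control, setting out from 15, 4 and 3 and returning at 17: Zn/ProPhenol alkynylation of the enal 15 with 4 (same ligand as step 3; enals are the best substrates) gives the 4R propargylic alcohol F5. In situ silylation with BSA gives the trimethylsilyl ether F6. The step 5 protocol followed by citric acid/MeOH work-up (desilylation and spontaneous lactonisation of the Z γ-hydroxy enoate) gives the 3-(borylmethyl)butenolide F7. Sc(OTf)3-catalysed allylboration of 3 with F7 occurs anti to the ring substituent at C6 (fixing C7) and through the chair gives the 8S alcohol F8, the C8 epimer. Mitsunobu esterification with methacrylic acid (PPh3, DIAD, THF, 0 °C) inverts C8 and gives 17.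

3. Step 3. The enolisable β,γ-unsaturated aldehyde may isomerise or self-condense under the zinc conditions and give modest ee. Fallback, setting out from 3 and 4 and returning at 6: add lithiated 4 (LiHMDS, THF, −78 °C) to 3 to give the racemic propargylic alcohol F9. Oxidise with Dess–Martin periodinane to the ynone F10. Asymmetric transfer hydrogenation with RuCl(p-cymene)[(R,R)-TsDPEN] in HCO2H/Et3N then gives 6.

**Further compounds**
F1 | step 5 | methyl (4R,6E)-8-[(tert-butyldimethylsilyl)oxy]-6-methyl-4-[(triethylsilyl)oxy]oct-6-en-2-ynoate | CC[Si](CC)(CC)O[C@H](C/C(C)=C/CO[Si](C)(C)C(C)(C)C)C#CC(=O)OC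
F2 | step 5 | analogue of 10 with OSiEt3 in place of the methacrylate (2Z allylboronate) | CC[Si](CC)(CC)O[C@H](C/C(C)=C/CO[Si](C)(C)C(C)(C)C)/C=C(/CB1OC(C)(C)C(C)(C)O1)\C(=O)OC
F3 | step 5 | analogue of 17 with OSiEt3 in place of the methacrylate at C8 | CC[Si](CC)(CC)O[C@H](C/C(C)=C/CO[Si](C)(C)C(C)(C)C)[C@H]1C(=C)C(=O)O[C@@H]1/C=C(\C)COC(C)=O
F4 | step 5 | analogue of 17 with free OH at C8 (same configurations) | O[C@H](C/C(C)=C/CO[Si](C)(C)C(C)(C)C)[C@H]1C(=C)C(=O)O[C@@H]1/C=C(\C)COC(C)=O
F5 | step 9 | methyl (4R,5E)-7-acetoxy-4-hydroxy-6-methylhept-5-en-2-ynoate | O[C@@H](C#CC(=O)OC)/C=C(\C)COC(C)=O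
F6 | step 9 | trimethylsilyl ether of F5 | C[Si](C)(C)O[C@@H](C#CC(=O)OC)/C=C(\C)COC(C)=O
F7 | step 9 | (R)-5-[(E)-3-acetoxy-2-methylprop-1-en-1-yl]-3-[(4,4,5,5-tetramethyl-1,3,2-dioxaborolan-2-yl)methyl]furan-2(5H)-one | O=C1O[C@H](/C=C(\C)COC(C)=O)C=C1CB2OC(C)(C)C(C)(C)O2
F8 | step 9 | C8 epimer (8S) of F4: 6R,7R lactone with free 8S hydroxyl and silyl ether intact | O[C@@H](C/C(C)=C/CO[Si](C)(C)C(C)(C)C)[C@H]1C(=C)C(=O)O[C@@H]1/C=C(\C)COC(C)=O
F9 | step 3 | racemic methyl (E)-8-[(tert-butyldimethylsilyl)oxy]-4-hydroxy-6-methyloct-6-en-2-ynoate | OC(C/C(C)=C/CO[Si](C)(C)C(C)(C)C)C#CC(=O)OC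
F10 | step 3 | methyl (E)-8-[(tert-butyldimethylsilyl)oxy]-6-methyl-4-oxooct-6-en-2-ynoate | O=C(C/C(C)=C/CO[Si](C)(C)C(C)(C)C)C#CC(=O)OC
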